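**Assumption:** The SMILES describes 2-hydroxy-3-icosyl-5-methoxy-1,4-benzoquinone (unbranched C20 chain, C27H46O4). It has no stereocentres or stereogenic alkenes, so the "single enantiomer" requirement does not apply and no stereocontrol is needed.

## Retrosynthetic overview
1. The only strategic bond is ring C3–C1' of the chain. It is disconnected as a reductive Knoevenagel-type alkylation of a hydroxyquinone by a C20 aldehyde.
2. The chain fragment is icosan-1-ol (1), oxidised to icosanal (2).
3. The ring fragment is 2,5-dimethoxy-1,4-benzoquinone (3), mono-hydrolysed to 2-hydroxy-5-methoxy-1,4-benzoquinone (4). Compound 4 has one enolic nucleophilic carbon, C3, so the regiochemistry is set by its structure.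
4. Coupling 2 and 4 with a Hantzsch ester gives the target (5) directly, with no protecting groups.
5. No ring is formed. The single six-membered quinone ring is bought intact in 3.

## Route

**Step 1**
Reactants: 1, icosan-1-ol (1-eicosanol)
Product: 2, icosanal, CH3(CH2)18CHO
Conditions: IBX (1.5 equiv), EtOAc, 80 °C, 3–4 h; cool, filter, concentrate; use fresh
Reagents that add atoms: none
Why: This hypervalent-iodine (IBX) alcohol oxidation stops at the aldehyde, the waxy alcohol dissolves in hot EtOAc, and the iodine by-products are removed by filtration.

**Step 2**
Reactants: 3, 2,5-dimethoxy-1,4-benzoquinone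
Product: 4, 2-hydroxy-5-methoxy-1,4-benzoquinone
Conditions: NaOH (1.05 equiv), THF–H2O 1:1, N2, 25→40 °C; filter off any unreacted 3; 1 M HCl to pH 1–2; EtOAc extraction
Reagents that add atoms: sodium hydroxide, [Na+].[OH-]
Why: This is a vinylogous-ester saponification by addition–elimination on a symmetric substrate, in which hydroxide supplies the new oxygen and methoxide leaves as methanol, and the vinylogous carboxylate formed consumes the single equivalent of base and deactivates the ring toward a second hydrolysis.

Atom balance for Step 2: C8H8O4 + H2O − CH3OH = C7H6O4.

**Step 3**
Reactants: 4, 2-hydroxy-5-methoxy-1,4-benzoquinone (1.0 equiv); 2, icosanal (1.2 equiv)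
Product: 5, irisoquin D (2-hydroxy-3-icosyl-5-methoxy-1,4-benzoquinone)
Conditions: L-proline (20 mol %), Hantzsch ester (diethyl 2,6-dimethyl-1,4-dihydropyridine-3,5-dicarboxylate, 1.1 equiv), CH2Cl2, 25 °C, 12–24 h; stir open to air during work-up; SiO2 (hexane/EtOAc, 0.5 % AcOH), then recrystallise
Reagents that add atoms: none
Why: This is an organocatalytic three-component reductive alkylation, in which an amine-catalysed Knoevenagel condensation at the only enolic carbon (C3) gives an o-quinone methide that the Hantzsch ester reduces by conjugate hydride transfer; C3 is then blocked so no over-alkylation occurs, the electron-rich quinone resists reduction (any hydroquinone re-oxidises in air), and no stereocentre is created.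

Atom balance for Step 3: C7H6O4 + C20H40O + 2 H − H2O = C27H46O4, which matches the target. Reactant 2 supplies all 20 chain carbons and loses its oxygen as water. The Hantzsch ester delivers only hydrogen.

## Compound list
1 | icosan-1-ol | CCCCCCCCCCCCCCCCCCCCO | starting material
2 | icosanal | CCCCCCCCCCCCCCCCCCCC=O | intermediate
3 | 2,5-dimethoxy-1,4-benzoquinone | COC1=CC(=O)C(OC)=CC1=O | starting material
4 | 2-hydroxy-5-methoxy-1,4-benzoquinone | COC1=CC(=O)C(O)=CC1=O | intermediate
5 | irisoquin D, 2-hydroxy-3-icosyl-5-methoxy-1,4-benzoquinone (achiral) | CCCCCCCCCCCCCCCCCCCCC1=C(O)C(=O)C=C(OC)C1=O | target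

## Summary
Total step count: 3 (convergent).
Longest linear sequence: 2 steps (1→2→5 or 3→4→5).

The route has only three steps, so all three are ranked below by risk, each with a fallback.

1. **Step 3.** The risks are alkylidene-bis(quinone) formation, displacement of OMe by proline, and quinone reduction.
   Fallback: form the C–C bond at the arene oxidation level.
   - Lithiate 1,2,4,5-tetramethoxybenzene (n-BuLi, THF/HMPA) and alkylate with 1-bromoicosane.
   - Oxidatively demethylate with CAN to 3-icosyl-2,5-dimethoxy-1,4-benzoquinone.
   - Selectively hydrolyse the hindered 2-OMe next to the chain with HClO4.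
2. **Step 2.** The risks are over-hydrolysis to 2,5-dihydroxybenzoquinone and slow heterogeneous reaction of the poorly soluble 3.
   Fallback: build 4 oxidatively rather than by hydrolysis.
   - Carry out Thiele–Winter acetoxylation of 2-methoxy-1,4-benzoquinone (Ac2O, H2SO4) to 1,2,4-triacetoxy-5-methoxybenzene.
   - Follow with acidic methanolysis and air oxidation to 4.
3. **Step 1.** The risks are wax-ester or acid by-products and trimerisation of the aldehyde on storage.
   Fallback: approach from the acid oxidation level.
   - Convert icosanoic acid to its Weinreb amide (CDI, MeNHOMe·HCl).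
   - Reduce with LiAlH4 at 0 °C to 2.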